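## Retrosynthetic overview

- The target comes from its 4'-O-benzyl, 5-O-methyl precursor by one-pot BCl3 unmasking: benzyl ether cleavage plus chelation-directed cleavage of the 5-OMe peri to the C4 carbonyl.
- That flavonol comes from a 2'-hydroxychalcone by Algar–Flynn–Oyamada oxidative cyclization, which makes the O1–C2 bond and installs the 3-OH in one operation.
- The chalcone comes from 2'-hydroxy-3',4',5',6'-tetramethoxyacetophenone (ring A, all oxygens in place) and 4-(benzyloxy)benzaldehyde (ring B) by Claisen–Schmidt condensation.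
- Ring order: rings A and B are bought intact; ring C (the pyranone) is the only ring formed, in step 2.

Assumption: the target has no stereocentre (planar, achiral flavonol), so no asymmetric step is needed, and 2'-hydroxy-3',4',5',6'-tetramethoxyacetophenone is taken as a catalogue compound.

## Route

Step 1
Reactants: 1 1-(2-hydroxy-3,4,5,6-tetramethoxyphenyl)ethan-1-one; 2 4-(benzyloxy)benzaldehyde
Product: 4 (E)-3-[4-(benzyloxy)phenyl]-1-(2-hydroxy-3,4,5,6-tetramethoxyphenyl)prop-2-en-1-one, via aldol adduct 3 (not isolated)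
Conditions: KOH (50% aq, 10 equiv), EtOH, 0 °C → rt, 36 h; then 2 M HCl to pH 3
Reagents that add atoms: none
Why: Claisen–Schmidt (crossed aldol) condensation, in which the methyl-ketone enolate of 1 adds to the non-enolizable aldehyde 2 and aldol 3 dehydrates by E1cB to the conjugated enone with the thermodynamically favoured E geometry, leaving no stereocentre.

Step 2
Reactants: 4 (E)-3-[4-(benzyloxy)phenyl]-1-(2-hydroxy-3,4,5,6-tetramethoxyphenyl)prop-2-en-1-one
Product: 6 2-[4-(benzyloxy)phenyl]-3-hydroxy-5,6,7,8-tetramethoxy-4H-chromen-4-one, via trans-dihydroflavonol 5 (not isolated)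
Conditions: 30% aq H2O2 (6 equiv), NaOH (2 M aq, 6 equiv), MeOH/THF, 0 °C → rt, 6 h; then 2 M HCl to pH 3
Reagents that add atoms: hydrogen peroxide, OO
Why: Algar–Flynn–Oyamada reaction, in which the 2'-phenoxide closes ring C by 6-endo oxa-Michael addition (favoured at the β-carbon by the electron-rich 4-benzyloxyphenyl group) while H2O2 hydroxylates the enolate, and alkaline H2O2 then dehydrogenates the racemic trans-3-hydroxyflavanone 5 to the flat flavonol so that its two transient stereocentres vanish.

Step 3
Reactants: 6 2-[4-(benzyloxy)phenyl]-3-hydroxy-5,6,7,8-tetramethoxy-4H-chromen-4-one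
Product: 8 3,5-dihydroxy-2-(4-hydroxyphenyl)-6,7,8-trimethoxy-4H-chromen-4-one (target), via debenzylated flavonol 7 (not isolated)
Conditions: BCl3 (1 M in CH2Cl2, 5 equiv), C6HMe5 (3 equiv), CH2Cl2, −78 °C, 1 h, then 0 °C → rt, 3 h; then 1 M aq HCl, rt
Reagents that add atoms: none
Why: Lewis-acid ether cleavage, in which BCl3 removes the benzyl group at −78 °C (the benzyl cation is trapped by pentamethylbenzene in a Friedel–Crafts alkylation) and on warming cleaves only the 5-OMe, activated through a six-membered boron chelate with the C4 carbonyl, while the 6-, 7- and 8-OMe groups have no such assistance.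

## Compound list

1 | 1-(2-hydroxy-3,4,5,6-tetramethoxyphenyl)ethan-1-one (2'-hydroxy-3',4',5',6'-tetramethoxyacetophenone) | CC(=O)c1c(O)c(OC)c(OC)c(OC)c1OC | starting material
2 | 4-(benzyloxy)benzaldehyde | O=Cc1ccc(OCc2ccccc2)cc1 | starting material
3 | 3-[4-(benzyloxy)phenyl]-3-hydroxy-1-(2-hydroxy-3,4,5,6-tetramethoxyphenyl)propan-1-one (aldol adduct, racemic, not isolated) | COc1c(OC)c(OC)c(C(=O)CC(O)c2ccc(OCc3ccccc3)cc2)c(O)c1OC | intermediate
4 | (E)-3-[4-(benzyloxy)phenyl]-1-(2-hydroxy-3,4,5,6-tetramethoxyphenyl)prop-2-en-1-one (2'-hydroxychalcone) | COc1c(OC)c(OC)c(C(=O)/C=C/c2ccc(OCc3ccccc3)cc2)c(O)c1OC | intermediate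
5 | trans-2-[4-(benzyloxy)phenyl]-3-hydroxy-5,6,7,8-tetramethoxychroman-4-one (racemic; the 2R,3R enantiomer is drawn; not isolated) | COc1c(OC)c(OC)c2c(c1OC)O[C@H](c1ccc(OCc3ccccc3)cc1)[C@@H](O)C2=O | intermediate
6 | 2-[4-(benzyloxy)phenyl]-3-hydroxy-5,6,7,8-tetramethoxy-4H-chromen-4-one | COc1c(OC)c(OC)c2c(=O)c(O)c(-c3ccc(OCc4ccccc4)cc3)oc2c1OC | intermediate
7 | 3-hydroxy-2-(4-hydroxyphenyl)-5,6,7,8-tetramethoxy-4H-chromen-4-one (boron-bound in the flask, not isolated) | COc1c(OC)c(OC)c2c(=O)c(O)c(-c3ccc(O)cc3)oc2c1OC | intermediate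
8 | 3,5-dihydroxy-2-(4-hydroxyphenyl)-6,7,8-trimethoxy-4H-chromen-4-one (3,5,4'-trihydroxy-6,7,8-trimethoxyflavone, achiral) | COc1c(OC)c(O)c2c(=O)c(O)c(-c3ccc(O)cc3)oc2c1OC | target

## Step count and risk

Total step count: 3. Longest linear sequence: 3 steps (1 → 4 → 6 → 8, with aldehyde 2 joined in step 1).

Most likely to fail, in order:

Step 2. A 6'-methoxy-2'-hydroxychalcone can divert to the aurone by attack at the α-carbon, which lowers or ruins the flavonol yield. The fallback sets out from 4 and comes back at 6. Oxidative cyclization of 4 with catalytic I2 in DMSO at 120 °C gives 2-[4-(benzyloxy)phenyl]-5,6,7,8-tetramethoxy-4H-chromen-4-one F4, a manifold that gives the flavone and no aurone. Epoxidation of its C2=C3 enol-ether bond with DMDO in acetone/CH2Cl2 (0 °C → rt) gives the racemic cis-fused 2-[4-(benzyloxy)phenyl]-2,3-epoxy-5,6,7,8-tetramethoxychroman-4-one F5, which is not isolated. Catalytic p-TsOH opens the epoxide at C2 and enolization delivers flavonol 6, from which step 3 follows unchanged.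

Step 3. The free 3-OH can tie up the C4 carbonyl as a five-membered borate and slow the 5-O-demethylation, and forcing the reaction risks loss of the 6-OMe. The fallback sets out from 6 and comes back at 8 with the two deprotections separated and run by different chemistry. Hydrogenolysis (H2, 1 atm, Pd/C, EtOAc/MeOH, rt) removes the benzyl group and gives 7 as an isolated compound. Anhydrous AlCl3 in MeCN at 60 °C, followed by warm dilute HCl to break the aluminium chelate, then cleaves only the carbonyl-chelated 5-OMe to give 8. This detour creates no compound outside the list (none F0).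

Step 1. The ketone is di-ortho-substituted and electron-rich, so condensation can be slow, and under strong base the chalcone can partly close to the flavanone or the aldehyde can disproportionate. The fallback sets out from 1 and comes back at 4, making the same C=C bond by olefination under neutral conditions. CuBr2 (2 equiv) in EtOAc/CHCl3 at reflux brominates only the acetyl methyl, since the ring is fully substituted, and gives 2-bromo-1-(2-hydroxy-3,4,5,6-tetramethoxyphenyl)ethan-1-one F1. PPh3 in toluene at rt gives [2-(2-hydroxy-3,4,5,6-tetramethoxyphenyl)-2-oxoethyl]triphenylphosphonium bromide F2. Aqueous Na2CO3 gives the stabilized ylide 1-(2-hydroxy-3,4,5,6-tetramethoxyphenyl)-2-(triphenyl-λ5-phosphanylidene)ethan-1-one F3. Wittig olefination of F3 with aldehyde 2 in toluene at reflux gives (E)-chalcone 4, from which step 2 follows unchanged.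

## Further compounds

F1 | step 1 | 2-bromo-1-(2-hydroxy-3,4,5,6-tetramethoxyphenyl)ethan-1-one | COc1c(OC)c(OC)c(C(=O)CBr)c(O)c1OC
F2 | step 1 | [2-(2-hydroxy-3,4,5,6-tetramethoxyphenyl)-2-oxoethyl]triphenylphosphonium bromide | COc1c(OC)c(OC)c(C(=O)C[P+](c2ccccc2)(c2ccccc2)c2ccccc2)c(O)c1OC.[Br-]
F3 | step 1 | 1-(2-hydroxy-3,4,5,6-tetramethoxyphenyl)-2-(triphenyl-λ5-phosphanylidene)ethan-1-one | COc1c(OC)c(OC)c(C(=O)C=P(c2ccccc2)(c2ccccc2)c2ccccc2)c(O)c1OC
F4 | step 2 | 2-[4-(benzyloxy)phenyl]-5,6,7,8-tetramethoxy-4H-chromen-4-one | COc1c(OC)c(OC)c2c(=O)cc(-c3ccc(OCc4ccccc4)cc3)oc2c1OC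
F5 | step 2 | 2-[4-(benzyloxy)phenyl]-2,3-epoxy-5,6,7,8-tetramethoxychroman-4-one (racemic, cis-fused epoxide, one enantiomer drawn) | COc1c(OC)c(OC)c2c(c1OC)O[C@@]1(c3ccc(OCc4ccccc4)cc3)O[C@H]1C2=O
F0 | step 3 | none | none
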